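**Retrosynthetic overview**

1. The target is a (2S)-5-hydroxy-7-methoxyflavanone whose ring-B para oxygen is O3 of kaempferol; the last disconnection removes four benzyl ethers from 15.
2. Key disconnection: ring C of the flavanone is cut at C2–C3 and at O1–C8a in one retro-step (aldol plus SNAr). This gives aldehyde 6, which brings C2 with its oxygen, and enol silane 12 of a 2-fluoroaryl methyl ketone.
3. Enabling feature: O1 sits on ring-A carbon C8a, which is ortho (through C4a) to the C4 carbonyl, and C3 is the alpha-carbon of that same carbonyl. One ketone therefore makes C3 a nucleophile and a C8a–F bond an SNAr site. The 5,7,8a-trioxygenated ring A maps onto symmetric 2,6-difluoro-4-methoxyacetophenone 10: one fluoride becomes the 5-oxygen, the other is the leaving group.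
4. Aldehyde 6 comes from SNAr of tri-O-benzylkaempferol 4 (from apigenin 1 by benzylation and C3-hydroxylation) on 4-fluorobenzaldehyde 5; ketone 10 comes from 3,5-difluoroanisole 7 by lithiation and acetylation.
5. Ring order: the flavonol rings arrive intact with apigenin, ring A of the flavanone arrives with 7, and ring C of the flavanone is the only ring formed, in step 7.

Key step: step 7

Assumption: the D-tryptophan-derived oxazaborolidinone is taken to direct the enol silane to the Si face of the formyl group of 6 (the L-tryptophan catalyst being taken to give Re-face addition with aromatic aldehydes); the sense would be checked on a model aldehyde and the other catalyst enantiomer used if it proves reversed.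

**Route**

Step 1
Reactants: 1 apigenin (5,7-dihydroxy-2-(4-hydroxyphenyl)-4H-chromen-4-one)
Product: 2 5,7-bis(benzyloxy)-2-[4-(benzyloxy)phenyl]-4H-chromen-4-one
Conditions: BnBr (4 equiv), K2CO3 (5 equiv), DMF, 80 °C
Reagents that add atoms: benzyl bromide, BrCc1ccccc1
Why: Williamson etherification (SN2 of the phenoxides on benzyl bromide) should protect all three phenols, the hydrogen-bonded 5-OH reacting last and needing the excess reagent and heat.

Step 2
Reactants: 2 5,7-bis(benzyloxy)-2-[4-(benzyloxy)phenyl]-4H-chromen-4-one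
Product: 4 5,7-bis(benzyloxy)-2-[4-(benzyloxy)phenyl]-3-hydroxy-4H-chromen-4-one (tri-O-benzylkaempferol), via flavone 2,3-epoxide 3 (not isolated)
Conditions: dimethyldioxirane (acetone solution, 3 equiv), CH2Cl2, 0 °C → rt; then p-TsOH·H2O (cat.), CH2Cl2, rt
Reagents that add atoms: dimethyldioxirane, CC1(C)OO1
Why: Dioxirane epoxidation of the enol-ether-like C2=C3 bond, followed by acid-catalysed epoxide opening and loss of H3, is the established way from 5,7-dialkoxyflavones to flavonols, and the aryl benzyl ethers should tolerate the neutral oxidant.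

Step 3
Reactants: 4 tri-O-benzylkaempferol; 5 4-fluorobenzaldehyde
Product: 6 4-({5,7-bis(benzyloxy)-2-[4-(benzyloxy)phenyl]-4-oxo-4H-chromen-3-yl}oxy)benzaldehyde
Conditions: K2CO3 (2 equiv), DMF, 100 °C, N2
Reagents that add atoms: none
Why: Nucleophilic aromatic substitution (SNAr): the acidic 3-OH gives an oxygen anion that displaces the fluoride para to the formyl group, and since every other oxygen is blocked only O3 can react.

Step 4
Reactants: 7 3,5-difluoroanisole; 8 N-methoxy-N-methylacetamide
Product: 10 1-(2,6-difluoro-4-methoxyphenyl)ethanone, via aryllithium 9 (not isolated)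
Conditions: n-BuLi (1.05 equiv), THF, −78 °C; then 8, −78 → 0 °C; aq. HCl
Reagents that add atoms: none
Why: Directed ortho-lithiation at the C–H flanked by both fluorines (the most acidic site), then acylation of the aryllithium by the N-methoxy-N-methylamide, whose chelated tetrahedral adduct stops the addition at the ketone stage.

Step 5
Reactants: 10 1-(2,6-difluoro-4-methoxyphenyl)ethanone
Product: 11 1-[2-(benzyloxy)-6-fluoro-4-methoxyphenyl]ethanone
Conditions: BnOH (1.05 equiv), KOtBu (1.1 equiv), THF, 0 °C → rt
Reagents that add atoms: benzyl alcohol, OCc1ccccc1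
Why: SNAr of benzyl oxide on a fluoride ortho to the acetyl group; the two fluorides are equivalent by symmetry and the benzyloxy group introduced first deactivates the ring, so the reaction should stop at mono-substitution.

Step 6
Reactants: 11 1-[2-(benzyloxy)-6-fluoro-4-methoxyphenyl]ethanone
Product: 12 {[1-(2-(benzyloxy)-6-fluoro-4-methoxyphenyl)ethenyl]oxy}trimethylsilane
Conditions: TMSOTf (1.3 equiv), Et3N (2 equiv), CH2Cl2, 0 °C
Reagents that add atoms: trimethylsilyl trifluoromethanesulfonate, C[Si](C)(C)OS(=O)(=O)C(F)(F)F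
Why: Soft enolisation and O-silylation of the methyl ketone (silyl enol ether formation), which has a single enolisable position and so can give only one regioisomer.

Step 7
Reactants: 12 {[1-(2-(benzyloxy)-6-fluoro-4-methoxyphenyl)ethenyl]oxy}trimethylsilane; 6 4-({5,7-bis(benzyloxy)-2-[4-(benzyloxy)phenyl]-4-oxo-4H-chromen-3-yl}oxy)benzaldehyde
Product: 15 (2S)-5-(benzyloxy)-2-[4-({5,7-bis(benzyloxy)-2-[4-(benzyloxy)phenyl]-4-oxo-4H-chromen-3-yl}oxy)phenyl]-7-methoxy-2,3-dihydro-4H-chromen-4-one, via silyl aldol 13 (not isolated), via ammonium aldolate 14 (not isolated)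
Conditions: (R)-2-butyl-4-(indol-3-ylmethyl)-3-tosyl-1,3,2-oxazaborolidin-5-one (from N-tosyl-D-tryptophan and n-BuB(OH)2, 20 mol%), 12 (1.1 equiv), EtCN/CH2Cl2, −78 °C; then Bu4N[Ph3SiF2] (30 mol%), DMF, −40 → 0 °C; AcOH quench
Reagents that add atoms: none
Why: Proposed new method: the boron Lewis acid activates the formyl group of 6 and enol silane 12 adds through an open transition state with silyl transfer to give silyl aldol 13 (C2–C3 bond); fluoride then frees alkoxide 14, which attacks the fluorine-bearing carbon of ring A ortho to the ketone through a carbonyl-stabilised anionic sigma-adduct (O1–C8a bond), and the fluoride that leaves desilylates the next molecule of 13, so fluoride is needed only as an initiator. The closest known reaction types are the oxazaborolidinone-catalysed Mukaiyama aldol of aryl methyl ketone enol silanes with aromatic aldehydes, the aldol–dihydropyranone annulation of 1-methoxy-3-silyloxybutadienes (of which this is the benzo-fused analogue, the ring-A fluoride standing in for methoxide), and fluoride-catalysed aryl ether formation from silyl ethers and activated aryl fluorides. Ring C closes by a 6-exo-trig addition–elimination at an aromatic carbon. The one new stereocentre, C2, is set in the aldol event by the catalyst, which is expected to shield the Re face of the aldehyde so that Si-face attack gives the S configuration, and the C2–O bond is not touched in the ring closure. The step needs the alkoxide to cyclise faster than it undergoes retro-aldol cleavage or the product opens by E1cB; the carbonyl ortho to fluorine, the six-membered transition state, the low temperature and the substoichiometric, weakly basic fluoride source are meant to secure this, and site selectivity is not an issue because only one C–F bond remains in ring A.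

Step 8
Reactants: 15 (2S)-5-(benzyloxy)-2-[4-({5,7-bis(benzyloxy)-2-[4-(benzyloxy)phenyl]-4-oxo-4H-chromen-3-yl}oxy)phenyl]-7-methoxy-2,3-dihydro-4H-chromen-4-one
Product: 16 (2S)-5-hydroxy-2-(4-{[5,7-dihydroxy-2-(4-hydroxyphenyl)-4-oxo-4H-chromen-3-yl]oxy}phenyl)-7-methoxy-2,3-dihydro-4H-chromen-4-one (target)
Conditions: H2 (1 atm), 10% Pd/C, EtOAc/MeOH, rt
Reagents that add atoms: none
Why: Catalytic hydrogenolysis of the four aryl benzyl ethers under neutral conditions, which avoids the base that would racemise C2 by ring opening and should leave the methyl ether, the flavonol C2=C3 bond and both ketones untouched.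

**Compound list**

1 | apigenin | O=c1cc(-c2ccc(O)cc2)oc2cc(O)cc(O)c12 | starting material
2 | 5,7-bis(benzyloxy)-2-[4-(benzyloxy)phenyl]-4H-chromen-4-one | O=c1cc(-c2ccc(OCc3ccccc3)cc2)oc2cc(OCc3ccccc3)cc(OCc3ccccc3)c12 | intermediate
3 | racemic 2,3-epoxide of flavone 2 (oxirane fused across C2–C3, cis by necessity) | O=C1C2OC2(c2ccc(OCc3ccccc3)cc2)Oc2cc(OCc3ccccc3)cc(OCc3ccccc3)c12 | intermediate
4 | 5,7-bis(benzyloxy)-2-[4-(benzyloxy)phenyl]-3-hydroxy-4H-chromen-4-one | O=c1c(O)c(-c2ccc(OCc3ccccc3)cc2)oc2cc(OCc3ccccc3)cc(OCc3ccccc3)c12 | intermediate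
5 | 4-fluorobenzaldehyde | O=Cc1ccc(F)cc1 | starting material
6 | 4-({5,7-bis(benzyloxy)-2-[4-(benzyloxy)phenyl]-4-oxo-4H-chromen-3-yl}oxy)benzaldehyde | O=Cc1ccc(Oc2c(-c3ccc(OCc4ccccc4)cc3)oc3cc(OCc4ccccc4)cc(OCc4ccccc4)c3c2=O)cc1 | intermediate
7 | 3,5-difluoroanisole | COc1cc(F)cc(F)c1 | starting material
8 | N-methoxy-N-methylacetamide | CON(C)C(C)=O | starting material
9 | (2,6-difluoro-4-methoxyphenyl)lithium | COc1cc(F)c([Li])c(F)c1 | intermediate
10 | 1-(2,6-difluoro-4-methoxyphenyl)ethanone | COc1cc(F)c(C(C)=O)c(F)c1 | intermediate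
11 | 1-[2-(benzyloxy)-6-fluoro-4-methoxyphenyl]ethanone | COc1cc(F)c(C(C)=O)c(OCc2ccccc2)c1 | intermediate
12 | {[1-(2-(benzyloxy)-6-fluoro-4-methoxyphenyl)ethenyl]oxy}trimethylsilane | COc1cc(F)c(C(=C)O[Si](C)(C)C)c(OCc2ccccc2)c1 | intermediate
13 | (3S)-1-[2-(benzyloxy)-6-fluoro-4-methoxyphenyl]-3-[4-({5,7-bis(benzyloxy)-2-[4-(benzyloxy)phenyl]-4-oxo-4H-chromen-3-yl}oxy)phenyl]-3-[(trimethylsilyl)oxy]propan-1-one | COc1cc(F)c(C(=O)C[C@H](O[Si](C)(C)C)c2ccc(Oc3c(-c4ccc(OCc5ccccc5)cc4)oc4cc(OCc5ccccc5)cc(OCc5ccccc5)c4c3=O)cc2)c(OCc2ccccc2)c1 | intermediate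
14 | tetrabutylammonium (S)-alkoxide obtained from 13 by loss of the silyl group | COc1cc(F)c(C(=O)C[C@H]([O-])c2ccc(Oc3c(-c4ccc(OCc5ccccc5)cc4)oc4cc(OCc5ccccc5)cc(OCc5ccccc5)c4c3=O)cc2)c(OCc2ccccc2)c1.CCCC[N+](CCCC)(CCCC)CCCC | intermediate
15 | (2S)-5-(benzyloxy)-2-[4-({5,7-bis(benzyloxy)-2-[4-(benzyloxy)phenyl]-4-oxo-4H-chromen-3-yl}oxy)phenyl]-7-methoxy-2,3-dihydro-4H-chromen-4-one | COc1cc(OCc3ccccc3)c2c(c1)O[C@H](c1ccc(Oc3c(-c4ccc(OCc5ccccc5)cc4)oc4cc(OCc5ccccc5)cc(OCc5ccccc5)c4c3=O)cc1)CC2=O | intermediate
16 | (2S)-5-hydroxy-2-(4-{[5,7-dihydroxy-2-(4-hydroxyphenyl)-4-oxo-4H-chromen-3-yl]oxy}phenyl)-7-methoxy-2,3-dihydro-4H-chromen-4-one | COc1cc(O)c2c(c1)O[C@H](c1ccc(Oc3c(-c4ccc(O)cc4)oc4cc(O)cc(O)c4c3=O)cc1)CC2=O | target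

**Step count and risks**

Total step count: 8. Longest linear sequence: 5 steps (steps 1, 2, 3, 7, 8; the branch through steps 4, 5, 6, 7, 8 is equally long).

Steps most likely to fail:

Step 7. What may go wrong: retro-aldol cleavage and re-addition of the alkoxide before the SNAr closure, or base-induced E1cB opening and re-closure of the flavanone, either of which would erode the configuration at C2. Binding of the boron catalyst to the chromone carbonyl of 6 instead of the formyl group would lower turnover and facial selectivity. Fallback (known chemistry): ring C is closed at the O1–C2 bond by a Mitsunobu reaction with inversion, a known route to 5,7-dioxygenated flavanones. It sets out from ketone 11 and aldehyde 6. The fluoride of 11 is exchanged for hydroxyl with 2-(methylsulfonyl)ethanol and NaH in DMF (SNAr, then E1cB loss of methyl vinyl sulfone, aq. HCl) to give 1-[2-(benzyloxy)-6-hydroxy-4-methoxyphenyl]ethanone F1. TMSOTf/Et3N converts this into the bis-silyl compound {[1-(2-(benzyloxy)-4-methoxy-6-[(trimethylsilyl)oxy]phenyl)ethenyl]oxy}trimethylsilane F2. Mukaiyama aldol of F2 with 6 under the enantiomeric, L-tryptophan-derived oxazaborolidinone should give the (R)-bis-silyl aldol F3, which is not isolated and is desilylated on work-up with dilute HCl to the (R)-3-hydroxy ketone phenol F4. PPh3/DIAD in THF at 0 °C then closes the ring with inversion at the carbinol carbon and gives 15, where the route is rejoined.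

Step 3. What may go wrong: sluggish substitution, because the flavonol 3-oxygen anion is hindered by the 2-aryl group and the C4 carbonyl, with degradation of the aldehyde or oxidative breakdown of the flavonolate at the temperature needed. Fallback: copper-catalysed Ullmann-type O-arylation of 4 with 4-iodobenzaldehyde (CuI 10 mol%, picolinic acid 20 mol%, K3PO4, DMSO, 90 °C, under N2 so that the copper flavonolate is not oxygenated). It sets out from 4 and comes back at 6; no compound outside the list is made (F0).

Step 8. What may go wrong: over-reduction by hydrogenolysis of the benzylic C2–O1 bond of the flavanone (ring opening to a dihydrochalcone), or incomplete cleavage of the hindered 5-O-benzyl groups. Fallback: non-reductive debenzylation of 15 by Lewis-acid benzyl transfer, BCl3 (8 equiv) with pentamethylbenzene as cation scavenger in CH2Cl2 at −78 °C, then MeOH/water. The 7-methoxy group, not peri to a carbonyl, should survive at this temperature. It sets out from 15 and comes back at 16; no compound outside the list is made (F0).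

Further compounds
F1 | step 7 | 1-[2-(benzyloxy)-6-hydroxy-4-methoxyphenyl]ethanone | COc1cc(O)c(C(C)=O)c(OCc2ccccc2)c1
F2 | step 7 | {[1-(2-(benzyloxy)-4-methoxy-6-[(trimethylsilyl)oxy]phenyl)ethenyl]oxy}trimethylsilane | COc1cc(O[Si](C)(C)C)c(C(=C)O[Si](C)(C)C)c(OCc2ccccc2)c1
F3 | step 7 | (3R)-1-{2-(benzyloxy)-4-methoxy-6-[(trimethylsilyl)oxy]phenyl}-3-[4-({5,7-bis(benzyloxy)-2-[4-(benzyloxy)phenyl]-4-oxo-4H-chromen-3-yl}oxy)phenyl]-3-[(trimethylsilyl)oxy]propan-1-one | COc1cc(O[Si](C)(C)C)c(C(=O)C[C@@H](O[Si](C)(C)C)c2ccc(Oc3c(-c4ccc(OCc5ccccc5)cc4)oc4cc(OCc5ccccc5)cc(OCc5ccccc5)c4c3=O)cc2)c(OCc2ccccc2)c1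
F4 | step 7 | (3R)-1-[2-(benzyloxy)-6-hydroxy-4-methoxyphenyl]-3-[4-({5,7-bis(benzyloxy)-2-[4-(benzyloxy)phenyl]-4-oxo-4H-chromen-3-yl}oxy)phenyl]-3-hydroxypropan-1-one | COc1cc(O)c(C(=O)C[C@@H](O)c2ccc(Oc3c(-c4ccc(OCc5ccccc5)cc4)oc4cc(OCc5ccccc5)cc(OCc5ccccc5)c4c3=O)cc2)c(OCc2ccccc2)c1
F0 | step 3 | none | none
F0 | step 8 | none | none
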